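Read the rate off the runs before believing any scheme, and ask which concentration sets its order. Here electrophile runs at a steady rate for 50 min into stirred nucleophile.

| setting | midnight | dawn | larch | cedar |
|---|---|---|---|---|
| electrophile | 0.068 M (fed, over 50 min) | 0.068 M (fed, over 50 min) | 0.068 M (fed, over 50 min) | 0.068 M (fed, over 50 min) |
| nucleophile | 0.69 equiv | 1.2 equiv | 0.900 equiv | 1.40 equiv |
| remark | run made earlier; the fed solution adds 0.20 times the starting volume | run made earlier; the fed solution adds 0.20 times the starting volume | the fed solution adds 0.20 times the starting volume | the fed solution adds 0.20 times the starting volume |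
| time |  |  | 5.0 h | 5.0 h |

| run | time / h | electrophile / % | product / % |
|---|---|---|---|
| midnight | 0.417 | 21.4 | 29.9 |
| midnight | 0.833 | 61.3 | 40.3 |
| midnight | 1.33 | 55.0 | 45.7 |
| midnight | 1.50 | 52.6 | 47.3 |
| midnight | 2.00 | 48.7 | 53.0 |
| midnight | 2.50 | 43.7 | 54.3 |
| dawn | 0.167 | 7.1 | 13.9 |
| dawn | 0.500 | 15.0 | 46.4 |
| dawn | 0.833 | 39.3 | 61.7 |
| dawn | 1.33 | 30.0 | 68.0 |
| dawn | 2.00 | 23.6 | 77.0 |
| dawn | 2.50 | 18.6 | 80.3 |

(readings scatter by 1 percentage point)

* part of the electrophile that has reacted at the end, larch
* part of the electrophile that has reacted at the end, cedar
* what raising the equivalents of nucleophile from its lowest to its highest value here does to the part of the electrophile that has reacted (changes below 5 percentage points count as none) (no change / it rises / it falls)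

- amounts are per litre of the starting volume; all of the dose is in the solution fed
- the numbers in the tables scatter with a standard deviation of 1 percentage point
- percentages count the whole charge, also what has not yet gone in

I climbed a ladder of rates, using the dawn run. During the feed, dawn's product formed at 8.83 /h per unit of electrophile present, a pseudo-first-order lifetime of 6.80 min. That is shorter than the feed, so dawn held 15.0 % of electrophile at 0.500 h. After the feed, dawn's figure was 0.385 /h, a lifetime of 2.60 h, longer than the feed but shorter than the 5.0 h asked. That figure, read off the readings, fell by a factor of 22.9, more than dawn's pool, the nucleophile not yet turned into product, which went from 0.736 at 0.500 h to 0.397 equivalents at 2.50 h. So I carried the late figure and not the early one.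

The late rate I took as second order, in electrophile and in that pool. Its late constant is the rate of product, in shares of the charge, over the electrophile share and the pool. Dawn gave 0.842 /h, midnight gave 0.778 /h, and I used their mean, 0.810 /h.

Interpolating the end-of-feed product between the runs gave 49.1 % for larch, and extrapolating gave 70.1 % for cedar. Running 0.810 /h for the remaining 4.17 h, I reckoned 76.6 % for larch and 95.0 % for cedar.

The forecast, holding that “an early fast phase has died away by the end of dosing”, gave 77 % for larch, 95 % for cedar, and for the trend, it rises.

The flask gave 77.1 % for larch, 95.5 % for cedar, and it rises, by 18 percentage points.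

    electrophile + nucleophile → acid set free + product (k = 0.0959 /M/s)
    nucleophile + acid set free ⇌ protonated nucleophile, settled at all times (K = 3880 /M)
    nucleophile + acid set free ⇌ idle adduct, settled at all times (K = 11.0 /M)
    crystals ⇌ acid set free, rate k4*(cs4 - [acid set free]) while solid is left; crystals form when [acid set free] > cs4 (solubility = 5.60 mM, k = 0.0662 /s)

In larch, [acid set free] stood at 0.00565 M at 0.833 h and 0.00561 M at 5.00 h, while crystals grew from 2.69 × 10⁻⁵ M to 0.0311 M; the fit without that loss of acid gave 71.7 % for larch. Starting 0.810 /h from larch's simulated 49.1 % at the end of the feed gives 76.6 % against 77.1 %. The flask like cedar but with 0.840 equiv of nucleophile, started from an end-of-feed product interpolated between the runs as 46.6 %, reckons to 73.0 % by the same constant, and it stood at 73.5 %.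

The earlier runs and the new flask were computed with made-up constants; noise was put on by code.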